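**Plan**
- Retrosynthesis: the oxolane C5–H bond is cut back to a 2-aryl oxocarbenium ion (lactol), the C5–aryl bond to an aryllithium plus a γ-lactone, and the lactone C2–O bond to a γ-keto imide.
- Enabling feature: the two trans methyl groups on ring carbons C3 and C4. With C3 and C4 they map onto a thiolane in which sulfur bridges the two methyl carbons, so the C3–CH3 and C4–CH3 bonds are cut back to a thiocarbonyl ylide and an (E)-alkene flanked by the C2 aroyl carbon and the C5 acyl carbon.
- Forward: veratrole and maleic anhydride give the (E)-aroylacrylic acid, which is joined to 4-benzyloxazolidin-2-one. The [3+2] cycloaddition closes the temporary thiolane, Raney Ni removes sulfur, ketone reduction closes the γ-lactone with release of the auxiliary, and aryllithium addition followed by silane reduction gives the oxolane.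
- Stereochemistry: C3/C4 trans from suprafacial addition to the (E)-alkene, their absolute sense from the auxiliary (diastereomers separated); C2 from Felkin–Anh reduction; C5 from face-selective hydride delivery to the oxocarbenium ion.

Key step: step 3

Assumption: the uncatalysed cycloaddition is run on whichever enantiomer of the 4-benzyl imide favours the (3S,4S) adduct, although the bias of such imides without a chelating Lewis acid is modest; chloromethyl trimethylsilylmethyl sulfide is taken as a purchasable reagent.

**Route**

Step 1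
Reactants: 1 veratrole; 2 maleic anhydride
Product: 3 (E)-4-(3,4-dimethoxyphenyl)-4-oxobut-2-enoic acid
Conditions: AlCl3 (2.2 equiv), CH2Cl2, 0 °C → rt; then ice/aq. HCl
Reagents that add atoms: none
Why: Friedel–Crafts acylation of the electron-rich arene by the AlCl3-activated anhydride occurs para to a methoxy group, and the first-formed (Z)-aroylacrylic acid isomerises under the acidic conditions to the conjugated (E)-acid.

Step 2
Reactants: 3 (E)-4-(3,4-dimethoxyphenyl)-4-oxobut-2-enoic acid; 4 4-benzyloxazolidin-2-one (enantiomer chosen for the (3S,4S) configuration of 9)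
Product: 6 4-benzyl-3-[(E)-4-(3,4-dimethoxyphenyl)-4-oxobut-2-enoyl]oxazolidin-2-one, via mixed pivalic anhydride 5 (not isolated)
Conditions: PivCl, Et3N, THF, −20 °C; then 4, LiCl, −20 °C → rt
Reagents that add atoms: none
Why: N-acylation through the pivalic mixed anhydride under the mild Et3N/LiCl protocol avoids strongly basic conditions that could trigger conjugate addition to the very electrophilic ene-dione, the hindered pivaloyl carbonyl steers the oxazolidinone nitrogen to the butenoyl carbonyl, and the (E) geometry is untouched.

Step 3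
Reactants: 6 4-benzyl-3-[(E)-4-(3,4-dimethoxyphenyl)-4-oxobut-2-enoyl]oxazolidin-2-one; 7 chloromethyl trimethylsilylmethyl sulfide
Product: 9 4-benzyl-3-[(3S,4S)-4-(3,4-dimethoxybenzoyl)thiolane-3-carbonyl]oxazolidin-2-one, via thiocarbonyl ylide 8 (not isolated)
Conditions: 7 (2 equiv, slow addition), CsF (4 equiv), MeCN, rt; diastereomers separated on SiO2 or by crystallisation
Reagents that add atoms: none
Why: Fluoride attacks silicon of 7 and the resulting α-thio carbanion expels chloride in a 1,3-elimination, releasing the parent thiocarbonyl ylide 8, an electron-rich dipole that adds to the doubly acceptor-substituted C=C of 6 in a concerted 1,3-dipolar [3+2] cycloaddition; the closest known reaction is the addition of this same ylide to chiral N-enoyl oxazolidinones and sultams. The thiolane is closed intermolecularly by simultaneous formation of its C2–C3 and C4–C5 bonds across the former alkene, so the symmetric dipole raises no regiochemical question and the aryl ketone and imide carbonyls are left alone. Because the addition is suprafacial on the alkene, the (E) geometry becomes the trans relationship of C3 and C4. Their absolute configuration is controlled by the benzyl group at C4 of the auxiliary, which screens one face of the s-cis enoyl imide, a preference expected to be only moderate without a chelating Lewis acid. The step therefore needs facial selectivity, and stereochemical purity is secured by the fact that the two possible adducts are diastereomers, so the (3S,4S) isomer 9 is carried on as a single compound after separation.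

Step 4
Reactants: 9 4-benzyl-3-[(3S,4S)-4-(3,4-dimethoxybenzoyl)thiolane-3-carbonyl]oxazolidin-2-one
Product: 10 4-benzyl-3-[(2S,3S)-4-(3,4-dimethoxyphenyl)-2,3-dimethyl-4-oxobutanoyl]oxazolidin-2-one
Conditions: Raney Ni (W-2, deactivated in refluxing acetone), acetone/EtOH, rt
Reagents that add atoms: none
Why: Raney Ni hydrogenolyses both C–S bonds (reductive desulfurisation), turning the CH2–S–CH2 bridge into two methyl groups without touching the two stereocentres, and deactivated nickel at room temperature is chosen so that the aryl ketone and the imide survive.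

Step 5
Reactants: 10 4-benzyl-3-[(2S,3S)-4-(3,4-dimethoxyphenyl)-2,3-dimethyl-4-oxobutanoyl]oxazolidin-2-one
Product: 12 (3S,4S,5S)-5-(3,4-dimethoxyphenyl)-3,4-dimethyloxolan-2-one, via hydroxy imide 11 (not isolated)
Conditions: NaBH4, CeCl3·7H2O, MeOH/THF, −40 °C → rt
Reagents that add atoms: none
Why: Under Luche conditions the ketone is reduced much faster than the imide, Felkin–Anh attack anti to the branched α-substituent should favour the (4S)-carbinol 11, and its oxygen then attacks the imide carbonyl in a 5-exo-trig acyl transfer that closes the all-trans γ-lactone and expels the recoverable auxiliary 4, any minor C5 epimer being removed at this stage.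

Step 6
Reactants: 12 (3S,4S,5S)-5-(3,4-dimethoxyphenyl)-3,4-dimethyloxolan-2-one; 13 5-bromo-1,2,3-trimethoxybenzene
Product: 15 (3S,4S,5S)-5-(3,4-dimethoxyphenyl)-3,4-dimethyl-2-(3,4,5-trimethoxyphenyl)oxolan-2-ol (anomer mixture), via 3,4,5-trimethoxyphenyllithium 14 (not isolated)
Conditions: 13, n-BuLi, THF, −78 °C; then 12, −78 °C; AcOH quench at −78 °C
Reagents that add atoms: none
Why: Bromine–lithium exchange generates the aryllithium 14, which adds only once to the lactone carbonyl because the tetrahedral alkoxide adduct does not collapse at −78 °C (aryllithium addition to a γ-lactone giving a lactol), and the low temperature with an acidic quench protects the enolisable C3 stereocentre.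

Step 7
Reactants: 15 (3S,4S,5S)-5-(3,4-dimethoxyphenyl)-3,4-dimethyl-2-(3,4,5-trimethoxyphenyl)oxolan-2-ol
Product: 17 5-methoxygalbelgin [(2S,3S,4S,5S)-2-(3,4-dimethoxyphenyl)-3,4-dimethyl-5-(3,4,5-trimethoxyphenyl)oxolane], via oxocarbenium ion 16 (not isolated)
Conditions: Et3SiH, BF3·OEt2, CH2Cl2, −78 °C → −20 °C
Reagents that add atoms: none
Why: BF3·OEt2 ionises the lactol to the 2-aryl oxocarbenium ion 16, which Et3SiH should reduce by inside attack on the envelope conformer with all substituents pseudo-equatorial, placing the new hydrogen cis to the neighbouring methyl group and hence the trimethoxyphenyl group trans to it, while the other benzylic centre is already trans and, if its p-methoxy-stabilised C–O bond opens at all, recloses to the same more stable arrangement (reductive deoxygenation of a cyclic hemiketal).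

**Compound list**

1 | veratrole (1,2-dimethoxybenzene) | COc1ccccc1OC | starting material
2 | maleic anhydride | O=C1OC(=O)C=C1 | starting material
3 | (E)-4-(3,4-dimethoxyphenyl)-4-oxobut-2-enoic acid | COc1ccc(cc1OC)C(=O)/C=C/C(=O)O | intermediate
4 | 4-benzyloxazolidin-2-one (one enantiomer; hand of the auxiliary not drawn here or in 6, 9–11 and F4) | O=C1NC(Cc2ccccc2)CO1 | starting material
5 | (E)-4-(3,4-dimethoxyphenyl)-4-oxobut-2-enoic pivalic anhydride | COc1ccc(cc1OC)C(=O)/C=C/C(=O)OC(=O)C(C)(C)C | intermediate
6 | 4-benzyl-3-[(E)-4-(3,4-dimethoxyphenyl)-4-oxobut-2-enoyl]oxazolidin-2-one | COc1ccc(cc1OC)C(=O)/C=C/C(=O)N2C(Cc3ccccc3)COC2=O | intermediate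
7 | chloromethyl trimethylsilylmethyl sulfide | C[Si](C)(C)CSCCl | starting material
8 | thioformaldehyde S-methylide (parent thiocarbonyl ylide) | [CH2-][S+]=C | intermediate
9 | 4-benzyl-3-[(3S,4S)-4-(3,4-dimethoxybenzoyl)thiolane-3-carbonyl]oxazolidin-2-one | COc1ccc(cc1OC)C(=O)[C@H]2CSC[C@@H]2C(=O)N3C(Cc4ccccc4)COC3=O | intermediate
10 | 4-benzyl-3-[(2S,3S)-4-(3,4-dimethoxyphenyl)-2,3-dimethyl-4-oxobutanoyl]oxazolidin-2-one | COc1ccc(cc1OC)C(=O)[C@@H](C)[C@H](C)C(=O)N2C(Cc3ccccc3)COC2=O | intermediate
11 | 4-benzyl-3-[(2S,3S,4S)-4-(3,4-dimethoxyphenyl)-4-hydroxy-2,3-dimethylbutanoyl]oxazolidin-2-one | COc1ccc(cc1OC)[C@@H](O)[C@@H](C)[C@H](C)C(=O)N2C(Cc3ccccc3)COC2=O | intermediate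
12 | (3S,4S,5S)-5-(3,4-dimethoxyphenyl)-3,4-dimethyloxolan-2-one | COc1ccc([C@H]2OC(=O)[C@@H](C)[C@@H]2C)cc1OC | intermediate
13 | 5-bromo-1,2,3-trimethoxybenzene | COc1cc(Br)cc(OC)c1OC | starting material
14 | 3,4,5-trimethoxyphenyllithium | [Li]c1cc(OC)c(OC)c(OC)c1 | intermediate
15 | (3S,4S,5S)-5-(3,4-dimethoxyphenyl)-3,4-dimethyl-2-(3,4,5-trimethoxyphenyl)oxolan-2-ol (anomer mixture) | COc1ccc([C@H]2OC(O)(c3cc(OC)c(OC)c(OC)c3)[C@@H](C)[C@@H]2C)cc1OC | intermediate
16 | (3S,4S,5S)-5-(3,4-dimethoxyphenyl)-3,4-dimethyl-2-(3,4,5-trimethoxyphenyl)-4,5-dihydro-3H-furan-1-ium (oxocarbenium ion) | COc1ccc([C@H]2[O+]=C(c3cc(OC)c(OC)c(OC)c3)[C@@H](C)[C@@H]2C)cc1OC | intermediate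
17 | 5-methoxygalbelgin, (2S,3S,4S,5S)-2-(3,4-dimethoxyphenyl)-3,4-dimethyl-5-(3,4,5-trimethoxyphenyl)oxolane | COc1ccc([C@H]2O[C@H](c3cc(OC)c(OC)c(OC)c3)[C@@H](C)[C@@H]2C)cc1OC | target

**Count and risks**

Total steps: 7. Longest linear sequence: 7 steps (from 1 to 17).

Steps most likely to fail:

Step 3. What may go wrong is weak discrimination between the two alkene faces, so that much material is lost to the (3R,4R) diastereomer or the separation becomes impractical. The fallback gives up auxiliary control and takes the two methyl-bearing stereocentres from a resolved building block. Known (2S,3S)-2,3-dimethylsuccinic acid would be closed with acetyl chloride to (3S,4S)-3,4-dimethyloxolane-2,5-dione F1. Because this anhydride is C2-symmetric, its AlCl3-mediated Friedel–Crafts acylation of veratrole 1 at 0 °C can give only (2S,3S)-4-(3,4-dimethoxyphenyl)-2,3-dimethyl-4-oxobutanoic acid F2. NaBH4 reduction under Felkin–Anh control would give (2S,3S,4S)-4-(3,4-dimethoxyphenyl)-4-hydroxy-2,3-dimethylbutanoic acid F3, which lactonises on acidification. This fallback sets out from 1 and returns to the route at 12.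

Step 4. What may go wrong is over-reduction of the aryl ketone on the nickel surface down to the benzylic methylene, or epimerisation of the enolisable centre next to the ketone. The fallback removes the ketone before sulfur is taken out. Luche reduction of 9 (NaBH4, CeCl3·7H2O, MeOH/THF, −40 °C) would give 4-benzyl-3-[(3S,4S)-4-[(S)-(3,4-dimethoxyphenyl)(hydroxy)methyl]thiolane-3-carbonyl]oxazolidin-2-one F4, in which the trans ring fusion disfavours lactonisation. Brief exposure to deactivated Raney Ni at 0 °C would then give the open-chain hydroxy imide 11, which closes to the lactone as in step 5. This fallback sets out from 9 and returns to the route at 12 by way of 11.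

Step 7. What may go wrong is hydride delivery to the wrong face of the oxocarbenium ion, proton loss to the enol ether with scrambling of the adjacent methyl centre, or reductive opening of the electron-rich benzylic C–O bond by the silane. The fallback sets the trimethoxyphenyl-bearing centre in the open chain and closes the ring at the other benzylic carbon. Lactol 15 would react with NaBH4 (MeOH, 0 °C) through its ring-opened tautomer (2S,3S,4S)-4-(3,4-dimethoxyphenyl)-4-hydroxy-2,3-dimethyl-1-(3,4,5-trimethoxyphenyl)butan-1-one F5, under Felkin–Anh control, to give (1S,2S,3S,4S)-1-(3,4-dimethoxyphenyl)-2,3-dimethyl-4-(3,4,5-trimethoxyphenyl)butane-1,4-diol F6. Catalytic p-TsOH in CH2Cl2 at 0 °C should ionise only the dimethoxyphenyl carbinol. Capture of that cation by the other hydroxyl, which keeps its configuration, closes the oxolane with the dimethoxyphenyl group trans to its neighbouring methyl. This fallback sets out from 15 and returns to the route at 17.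

**Further compounds**

F1 | step 3 | (3S,4S)-3,4-dimethyloxolane-2,5-dione | C[C@@H]1C(=O)OC(=O)[C@H]1C
F2 | step 3 | (2S,3S)-4-(3,4-dimethoxyphenyl)-2,3-dimethyl-4-oxobutanoic acid | COc1ccc(cc1OC)C(=O)[C@@H](C)[C@H](C)C(=O)O
F3 | step 3 | (2S,3S,4S)-4-(3,4-dimethoxyphenyl)-4-hydroxy-2,3-dimethylbutanoic acid | COc1ccc(cc1OC)[C@@H](O)[C@@H](C)[C@H](C)C(=O)O
F4 | step 4 | 4-benzyl-3-[(3S,4S)-4-[(S)-(3,4-dimethoxyphenyl)(hydroxy)methyl]thiolane-3-carbonyl]oxazolidin-2-one | COc1ccc(cc1OC)[C@@H](O)[C@H]2CSC[C@@H]2C(=O)N3C(Cc4ccccc4)COC3=O
F5 | step 7 | (2S,3S,4S)-4-(3,4-dimethoxyphenyl)-4-hydroxy-2,3-dimethyl-1-(3,4,5-trimethoxyphenyl)butan-1-one | COc1ccc(cc1OC)[C@@H](O)[C@@H](C)[C@H](C)C(=O)c2cc(OC)c(OC)c(OC)c2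
F6 | step 7 | (1S,2S,3S,4S)-1-(3,4-dimethoxyphenyl)-2,3-dimethyl-4-(3,4,5-trimethoxyphenyl)butane-1,4-diol | COc1ccc(cc1OC)[C@@H](O)[C@@H](C)[C@H](C)[C@H](O)c2cc(OC)c(OC)c(OC)c2
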